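**Retrosynthetic overview**
1. The target acid comes from its 2-(trimethylsilyl)ethyl (TMSE) ester 24 by fluoride cleavage.
2. The only ring (11-membered) is closed last at C5–C6 by an asymmetric Ni/Cr (Nozaki–Hiyama–Kishi) macrocyclisation of iodo-aldehyde 22, which sets C6.
3. The C1–C11 bond joins the two halves: Ni-catalysed reductive cross-electrophile coupling of (Z)-2-bromo-enoate 19 with β-acyloxy iodide 9 (proposed new step).
4. East half 9: (S)-epichlorohydrin plus prenyl Grignard (C10 from the chiral pool), then acylation, hydroboration, Finkelstein.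
5. West half 19: pent-4-yn-1-ol (Ru hydrosilylation, oxidation) plus a bromo-ylide made from bromoacetyl bromide.

Assumption: the SMILES is read as (1E,6S,10S)-6-hydroxy-8,8-dimethyl-5-methylidene-10-(3-methylbutanoyloxy)cycloundec-1-ene-1-carboxylic acid; the antipode of the Kishi ligand in step 13 is fixed by a model coupling.

**Step 1**
Reactants: 1 1-chloro-3-methylbut-2-ene; 2 (S)-epichlorohydrin
Product: 4 (S)-1-chloro-4,4-dimethylhex-5-en-2-ol, via prenylmagnesium chloride 3 (not isolated)
Conditions: Mg, THF, 0 °C; then 2, THF, −40 → 0 °C; aq. NH4Cl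
Reagents that add atoms: none
Why: Grignard formation and γ-selective (SE2′) opening of the epoxide CH2 by the allylic Grignard reagent build the CH2–CMe2–CH=CH2 arm, and the C–O bond at the stereocentre is untouched, so (S)-2 delivers C10 of the target.

**Step 2**
Reactants: 4 (S)-1-chloro-4,4-dimethylhex-5-en-2-ol; 5 3-methylbutanoyl chloride
Product: 6 (S)-1-chloro-4,4-dimethylhex-5-en-2-yl 3-methylbutanoate
Conditions: pyridine, DMAP (cat.), CH2Cl2, 0 °C → rt
Reagents that add atoms: none
Why: DMAP-catalysed O-acylation installs the isovalerate before any carboxyl group is present, so the γ-oxygen can never lactonise later; the stereocentre is not involved.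

**Step 3**
Reactants: 6 (S)-1-chloro-4,4-dimethylhex-5-en-2-yl 3-methylbutanoate
Product: 8 (S)-1-chloro-6-hydroxy-4,4-dimethylhexan-2-yl 3-methylbutanoate, via B-alkyl-9-BBN adduct 7 (not isolated)
Conditions: 9-BBN, THF, 0 °C → rt; then 30% H2O2, aq. NaOAc, 0 °C → rt
Reagents that add atoms: hydrogen peroxide, OO
Why: Brown hydroboration–oxidation with 9-BBN is anti-Markovnikov on the vinyl group and leaves the ester and alkyl chloride alone; buffered peroxide keeps the ester.

**Step 4**
Reactants: 8 (S)-1-chloro-6-hydroxy-4,4-dimethylhexan-2-yl 3-methylbutanoate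
Product: 9 (S)-6-hydroxy-1-iodo-4,4-dimethylhexan-2-yl 3-methylbutanoate
Conditions: NaI (5 equiv), butan-2-one, reflux
Reagents that add atoms: sodium iodide, [Na+].[I-]
Why: Finkelstein halide exchange (SN2 at the primary carbon, driven by NaCl precipitation) gives the iodide needed for radical generation; the stereocentre is not touched.

**Step 5**
Reactants: 10 pent-4-yn-1-ol
Product: 11 4-(triethylsilyl)pent-4-en-1-ol
Conditions: [Cp*Ru(MeCN)3]PF6 (1 mol %), Et3SiH, CH2Cl2, 0 °C → rt
Reagents that add atoms: triethylsilane, CC[SiH](CC)CC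
Why: Trost Ru-catalysed Markovnikov hydrosilylation of a terminal alkyne gives the 1,1-disubstituted vinylsilane, a masked 2-iodoalkene that is inert to the later nickel coupling.

**Step 6**
Reactants: 11 4-(triethylsilyl)pent-4-en-1-ol
Product: 12 4-(triethylsilyl)pent-4-enal
Conditions: Dess–Martin periodinane, CH2Cl2, 0 °C → rt
Reagents that add atoms: none
Why: Dess–Martin oxidation takes the primary alcohol to the aldehyde without touching the vinylsilane.

**Step 7**
Reactants: 13 bromoacetyl bromide
Product: 14 2-(trimethylsilyl)ethyl bromoacetate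
Conditions: 2-(trimethylsilyl)ethanol, pyridine, CH2Cl2, −20 → 0 °C
Reagents that add atoms: 2-(trimethylsilyl)ethanol, C[Si](C)(C)CCO
Why: Esterification at the acyl bromide, which is far more reactive than the alkyl bromide, installs a carboxyl protecting group that fluoride removes without harming the isovalerate.

**Step 8**
Reactants: 14 2-(trimethylsilyl)ethyl bromoacetate
Product: 16 2-(trimethylsilyl)ethyl (triphenylphosphoranylidene)acetate, via phosphonium bromide 15 (not isolated)
Conditions: PPh3, toluene, rt; then 1 M NaOH, CH2Cl2, 0 °C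
Reagents that add atoms: triphenylphosphine, c1ccc(cc1)P(c1ccccc1)c1ccccc1
Why: SN2 quaternisation of PPh3 followed by deprotonation gives the stabilised Wittig ylide.

**Step 9**
Reactants: 16 2-(trimethylsilyl)ethyl (triphenylphosphoranylidene)acetate; 12 4-(triethylsilyl)pent-4-enal
Product: 19 2-(trimethylsilyl)ethyl (Z)-2-bromo-6-(triethylsilyl)hepta-2,6-dienoate, via bromophosphonium succinimidate 17 (not isolated), via bromo ylide 18 (not isolated)
Conditions: NBS, CH2Cl2, −20 °C; then K2CO3, 12, rt
Reagents that add atoms: N-bromosuccinimide, O=C1CCC(=O)N1Br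
Why: One-pot ylide bromination and Wittig olefination with the stabilised bromo ylide places the ester trans to the chain, giving mainly the (Z)-2-bromo-enoate; the minor isomer is removed by chromatography.

**Step 10**
Reactants: 19 2-(trimethylsilyl)ethyl (Z)-2-bromo-6-(triethylsilyl)hepta-2,6-dienoate; 9 (S)-6-hydroxy-1-iodo-4,4-dimethylhexan-2-yl 3-methylbutanoate
Product: 20 2-(trimethylsilyl)ethyl (2E)-2-[(2S)-6-hydroxy-4,4-dimethyl-2-(3-methylbutanoyloxy)hexyl]-6-(triethylsilyl)hepta-2,6-dienoate
Conditions: NiBr2·glyme (10 mol %), 4,4′-di-tert-butyl-2,2′-bipyridine (12 mol %), Mn powder (3 equiv), NaI (0.5 equiv), DMA, 25 °C; 9 (1.5 equiv)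
Reagents that add atoms: none
Why: Proposed new method: a stereoretentive Ni-catalysed reductive cross-electrophile coupling of a 2-bromo-2-enoate with a β-acyloxy primary alkyl iodide, in which Ni(0) inserts into the activated C(sp2)–Br bond, the primary radical formed from 9 by halogen abstraction is captured at nickel faster than it can undergo 1,2-acyloxy shift or Giese addition, and C(sp2)–C(sp3) reductive elimination from Ni(III) forms C1–C11 with the bromide geometry retained (the product is also the thermodynamically preferred enoate isomer), while no β-oxygenated carbanion that could eliminate is ever formed; the closest known reaction type is the bipyridine–nickel/Mn reductive coupling of alkenyl bromides with primary alkyl halides, not yet shown for α-halo enoates with this kind of alkyl partner.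

**Step 11**
Reactants: 20 (vinylsilane alcohol from step 10)
Product: 21 2-(trimethylsilyl)ethyl (2E)-2-[(2S)-6-hydroxy-4,4-dimethyl-2-(3-methylbutanoyloxy)hexyl]-6-iodohepta-2,6-dienoate
Conditions: NIS (1.2 equiv), (CF3)2CHOH, 0 °C, dark; aq. Na2S2O3
Reagents that add atoms: N-iodosuccinimide, O=C1CCC(=O)N1I
Why: Electrophilic ipso-iododesilylation of the 1,1-disubstituted vinylsilane in hexafluoroisopropanol gives the 2-iodoalkene, while the electron-poor enoate, the esters and the alcohol do not react.

**Step 12**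
Reactants: 21 (iodo alcohol from step 11)
Product: 22 2-(trimethylsilyl)ethyl (2E)-2-[(2S)-4,4-dimethyl-2-(3-methylbutanoyloxy)-6-oxohexyl]-6-iodohepta-2,6-dienoate
Conditions: Dess–Martin periodinane, CH2Cl2, 0 °C → rt
Reagents that add atoms: none
Why: Dess–Martin oxidation gives the aldehyde under neutral conditions that leave the vinyl iodide, the enoate and both esters intact.

**Step 13**
Reactants: 22 (iodo aldehyde from step 12)
Product: 24 2-(trimethylsilyl)ethyl (1E,6S,10S)-6-hydroxy-8,8-dimethyl-5-methylidene-10-(3-methylbutanoyloxy)cycloundec-1-ene-1-carboxylate, via alkenylchromium(III) species 23 (not isolated)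
Conditions: CrCl2 (4 equiv), Kishi chiral oxazoline–sulfonamide ligand (4.4 equiv), Et3N (4.4 equiv), NiCl2·(2,9-dimethyl-1,10-phenanthroline) (5 mol %), THF/MeCN, rt; 22 added by syringe pump to 2 mM
Reagents that add atoms: none
Why: Intramolecular Nozaki–Hiyama–Kishi coupling (Ni inserts into C–I, transmetalation to Cr(III), addition to the aldehyde) closes the 11-membered ring at C5–C6, helped by the gem-dimethyl group and the cis-configured ring alkene, and the chiral sulfonamide ligand on chromium sets the (S)-carbinol at C6 under reagent control.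

**Step 14**
Reactants: 24 (macrocyclic TMSE ester from step 13)
Product: 25 (1E,6S,10S)-6-hydroxy-8,8-dimethyl-5-methylidene-10-(3-methylbutanoyloxy)cycloundec-1-ene-1-carboxylic acid (CNP0400752.1)
Conditions: TBAF, THF, 0 °C → rt; then 0.5 M HCl work-up at 0 °C
Reagents that add atoms: none
Why: Fluoride-induced fragmentation of the 2-(trimethylsilyl)ethyl ester (β-elimination of ethene and Me3SiF) frees the acid, while the isovalerate and the allylic alcohol remain and no stereocentre is touched.

**Compound list**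
1 | 1-chloro-3-methylbut-2-ene (prenyl chloride) | CC(C)=CCCl | starting material
2 | (S)-2-(chloromethyl)oxirane ((S)-epichlorohydrin) | ClC[C@@H]1CO1 | starting material
3 | (3-methylbut-2-en-1-yl)magnesium chloride | CC(C)=CC[Mg]Cl | intermediate
4 | (S)-1-chloro-4,4-dimethylhex-5-en-2-ol | ClC[C@@H](O)CC(C)(C)C=C | intermediate
5 | 3-methylbutanoyl chloride (isovaleryl chloride) | CC(C)CC(=O)Cl | starting material
6 | (S)-1-chloro-4,4-dimethylhex-5-en-2-yl 3-methylbutanoate | ClC[C@@H](OC(=O)CC(C)C)CC(C)(C)C=C | intermediate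
7 | (S)-6-(9-borabicyclo[3.3.1]nonan-9-yl)-1-chloro-4,4-dimethylhexan-2-yl 3-methylbutanoate | ClC[C@@H](OC(=O)CC(C)C)CC(C)(C)CCB1C2CCCC1CCC2 | intermediate
8 | (S)-1-chloro-6-hydroxy-4,4-dimethylhexan-2-yl 3-methylbutanoate | ClC[C@@H](OC(=O)CC(C)C)CC(C)(C)CCO | intermediate
9 | (S)-6-hydroxy-1-iodo-4,4-dimethylhexan-2-yl 3-methylbutanoate | IC[C@@H](OC(=O)CC(C)C)CC(C)(C)CCO | intermediate
10 | pent-4-yn-1-ol | C#CCCCO | starting material
11 | 4-(triethylsilyl)pent-4-en-1-ol | C=C([Si](CC)(CC)CC)CCCO | intermediate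
12 | 4-(triethylsilyl)pent-4-enal | C=C([Si](CC)(CC)CC)CCC=O | intermediate
13 | bromoacetyl bromide | BrCC(=O)Br | starting material
14 | 2-(trimethylsilyl)ethyl bromoacetate | BrCC(=O)OCC[Si](C)(C)C | intermediate
15 | {2-oxo-2-[2-(trimethylsilyl)ethoxy]ethyl}triphenylphosphonium bromide | C[Si](C)(C)CCOC(=O)C[P+](c1ccccc1)(c1ccccc1)c1ccccc1.[Br-] | intermediate
16 | 2-(trimethylsilyl)ethyl (triphenylphosphoranylidene)acetate | C[Si](C)(C)CCOC(=O)C=P(c1ccccc1)(c1ccccc1)c1ccccc1 | intermediate
17 | {1-bromo-2-oxo-2-[2-(trimethylsilyl)ethoxy]ethyl}triphenylphosphonium succinimidate | C[Si](C)(C)CCOC(=O)C(Br)[P+](c1ccccc1)(c1ccccc1)c1ccccc1.O=C1CCC(=O)[N-]1 | intermediate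
18 | 2-(trimethylsilyl)ethyl bromo(triphenylphosphoranylidene)acetate | C[Si](C)(C)CCOC(=O)C(Br)=P(c1ccccc1)(c1ccccc1)c1ccccc1 | intermediate
19 | 2-(trimethylsilyl)ethyl (Z)-2-bromo-6-(triethylsilyl)hepta-2,6-dienoate | C=C([Si](CC)(CC)CC)CC/C=C(\Br)C(=O)OCC[Si](C)(C)C | intermediate
20 | 2-(trimethylsilyl)ethyl (2E)-2-[(2S)-6-hydroxy-4,4-dimethyl-2-(3-methylbutanoyloxy)hexyl]-6-(triethylsilyl)hepta-2,6-dienoate | C=C([Si](CC)(CC)CC)CC/C=C(/C(=O)OCC[Si](C)(C)C)C[C@@H](OC(=O)CC(C)C)CC(C)(C)CCO | intermediate
21 | 2-(trimethylsilyl)ethyl (2E)-2-[(2S)-6-hydroxy-4,4-dimethyl-2-(3-methylbutanoyloxy)hexyl]-6-iodohepta-2,6-dienoate | C=C(I)CC/C=C(/C(=O)OCC[Si](C)(C)C)C[C@@H](OC(=O)CC(C)C)CC(C)(C)CCO | intermediate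
22 | 2-(trimethylsilyl)ethyl (2E)-2-[(2S)-4,4-dimethyl-2-(3-methylbutanoyloxy)-6-oxohexyl]-6-iodohepta-2,6-dienoate | C=C(I)CC/C=C(/C(=O)OCC[Si](C)(C)C)C[C@@H](OC(=O)CC(C)C)CC(C)(C)CC=O | intermediate
23 | alkenylchromium(III) dichloride derived from 22 (Cr in place of I) | C=C([Cr](Cl)Cl)CC/C=C(/C(=O)OCC[Si](C)(C)C)C[C@@H](OC(=O)CC(C)C)CC(C)(C)CC=O | intermediate
24 | 2-(trimethylsilyl)ethyl (1E,6S,10S)-6-hydroxy-8,8-dimethyl-5-methylidene-10-(3-methylbutanoyloxy)cycloundec-1-ene-1-carboxylate | C=C1CC/C=C(/C(=O)OCC[Si](C)(C)C)C[C@@H](OC(=O)CC(C)C)CC(C)(C)C[C@@H]1O | intermediate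
25 | (1E,6S,10S)-6-hydroxy-8,8-dimethyl-5-methylidene-10-(3-methylbutanoyloxy)cycloundec-1-ene-1-carboxylic acid | C=C1CC/C=C(/C(=O)O)C[C@@H](OC(=O)CC(C)C)CC(C)(C)C[C@@H]1O | target

**Step count**
Total steps: 14. Longest linear sequence: 9 (steps 1, 2, 3, 4, 10, 11, 12, 13, 14). The west half (steps 5, 6, 9) and the ylide branch (steps 7, 8) run in parallel.

**Three steps most likely to fail**

Step 10 (the proposed new coupling). Risks are hydrodebromination or homocoupling of 19, loss of alkene geometry at nickel, and radical side reactions of 9. The fallback uses known chemistry only; it sets out from 14 (with 9 and 12) and comes back at 20. Arbuzov reaction of 14 with trimethyl phosphite (neat, 100 °C) gives 2-(trimethylsilyl)ethyl (dimethoxyphosphoryl)acetate F1. Its sodium salt (NaH, DMF, 0 °C) is C-alkylated with iodide 9 (50 °C) to the α-substituted phosphonate, 2-(trimethylsilyl)ethyl (4S)-2-(dimethoxyphosphoryl)-8-hydroxy-6,6-dimethyl-4-(3-methylbutanoyloxy)octanoate F2 (epimers at C2). Horner–Wadsworth–Emmons olefination of F2 with aldehyde 12 (LiCl, DBU, MeCN) gives the (E)-enoate 20.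

Step 13 (11-membered closure with reagent control at C6). The main risk is poor diastereoselectivity. The fallback sets out from 22 and comes back at 24, and moves stereocontrol from the C–C bond formation to a ketone reduction. Cyclisation of 22 with ligand-free CrCl2/NiCl2 (cat.) in DMSO/THF at high dilution gives, through 23, a mixture of 24 and its C6 epimer, 2-(trimethylsilyl)ethyl (1E,6R,10S)-6-hydroxy-8,8-dimethyl-5-methylidene-10-(3-methylbutanoyloxy)cycloundec-1-ene-1-carboxylate F3. Dess–Martin oxidation of the mixture gives the cross-conjugated enone, 2-(trimethylsilyl)ethyl (1E,10S)-8,8-dimethyl-5-methylidene-10-(3-methylbutanoyloxy)-6-oxocycloundec-1-ene-1-carboxylate F4. Corey–Bakshi–Shibata reduction of F4 with (R)-Me-CBS and catecholborane (toluene, −40 °C, alkenyl as the large group) gives the (6S)-alcohol 24.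

Step 4 (Finkelstein on a β-acyloxy chloride). The exchange may be slow, and acyloxy participation could scramble the ester position. The fallback sets out from 4 and comes back at 9, bringing in iodide and ester together by epoxide opening. Treating 4 with NaOH (Et2O/H2O) gives (S)-2-(2,2-dimethylbut-3-en-1-yl)oxirane F5. Isovaleryl chloride 5 and NaI in MeCN form 3-methylbutanoyl iodide F6 in the flask, which opens F5 at the terminal carbon to give (S)-1-iodo-4,4-dimethylhex-5-en-2-yl 3-methylbutanoate F7 with the C–O bond at the stereocentre retained. Hydroboration of F7 with 9-BBN gives the B-alkyl-9-BBN adduct F8, which buffered H2O2 oxidises to 9.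

**Further compounds**
F1 | step 10 | 2-(trimethylsilyl)ethyl (dimethoxyphosphoryl)acetate | COP(=O)(OC)CC(=O)OCC[Si](C)(C)C
F2 | step 10 | 2-(trimethylsilyl)ethyl (4S)-2-(dimethoxyphosphoryl)-8-hydroxy-6,6-dimethyl-4-(3-methylbutanoyloxy)octanoate | COP(=O)(OC)C(C(=O)OCC[Si](C)(C)C)C[C@@H](OC(=O)CC(C)C)CC(C)(C)CCO
F3 | step 13 | 2-(trimethylsilyl)ethyl (1E,6R,10S)-6-hydroxy-8,8-dimethyl-5-methylidene-10-(3-methylbutanoyloxy)cycloundec-1-ene-1-carboxylate | C=C1CC/C=C(/C(=O)OCC[Si](C)(C)C)C[C@@H](OC(=O)CC(C)C)CC(C)(C)C[C@H]1O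
F4 | step 13 | 2-(trimethylsilyl)ethyl (1E,10S)-8,8-dimethyl-5-methylidene-10-(3-methylbutanoyloxy)-6-oxocycloundec-1-ene-1-carboxylate | C=C1CC/C=C(/C(=O)OCC[Si](C)(C)C)C[C@@H](OC(=O)CC(C)C)CC(C)(C)CC1=O
F5 | step 4 | (S)-2-(2,2-dimethylbut-3-en-1-yl)oxirane | C1[C@@H](O1)CC(C)(C)C=C
F6 | step 4 | 3-methylbutanoyl iodide | CC(C)CC(=O)I
F7 | step 4 | (S)-1-iodo-4,4-dimethylhex-5-en-2-yl 3-methylbutanoate | IC[C@@H](OC(=O)CC(C)C)CC(C)(C)C=C
F8 | step 4 | (S)-6-(9-borabicyclo[3.3.1]nonan-9-yl)-1-iodo-4,4-dimethylhexan-2-yl 3-methylbutanoate | IC[C@@H](OC(=O)CC(C)C)CC(C)(C)CCB1C2CCCC1CCC2
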